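**Retrosynthetic overview**
1. Target 17 ⇐ acetal 14: the lactone CH2 (C5 of the five-membered lactone ring; ring atoms O1, C2(=O), C3, C4, C5) is carried at the aldehyde level as a chiral l-menthyl acetal and released last by hydroxide opening, NaBH4 reduction and relactonisation.
2. 14 ⇐ butenolide 11 + acid 12: key disconnection of the bond between ring carbon C4 and its benzylic CH2; forward, a photoredox decarboxylative radical conjugate addition of 3,4,5-trimethoxyphenylacetic acid to C4, then base equilibration of C3 in the same flask.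
3. Enabling feature: C4 is β to the lactone carbonyl C2 and next to the oxygen-bearing C5, so a C3=C4 double bond plus an acetal at C5 makes C4 an electrophilic, face-differentiated radical acceptor; its partner, the CH2 on the electron-rich 3,4,5-trimethoxyphenyl ring, is a nucleophilic benzylic radical available from the arylacetic acid by loss of CO2.
4. 11 ⇐ bromobutenolide 8 + benzylzinc 10 (Negishi coupling); 8 ⇐ menthyloxybutenolide 6 (bromination–dehydrobromination); 6 ⇐ furfural 1 + (−)-menthol 4.
5. Ring order: the lactone ring is the only ring made; it is formed first (steps 1–2), kept through the key step, and opened and re-closed in step 6; both aromatic rings are bought.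

Key step: step 5

Assumption: l-menthyl means (1R,2S,5R)-2-isopropyl-5-methylcyclohexyl; 3,4,5-trimethoxybenzyl bromide, used only in fallbacks, is a purchased reagent.

**Route**

Step 1
Reactants: 1 furfural
Product: 3 5-hydroxyfuran-2(5H)-one (racemic hemiacetal), via furan endoperoxide 2 (not isolated)
Conditions: O2 (1 atm), rose bengal (cat.), MeOH, visible light, 20 °C
Reagents that add atoms: oxygen, O=O
Why: Dye-sensitised singlet-oxygen [4+2] photooxygenation of the furan gives the 2,5-endoperoxide, which methanol fragments with loss of the formyl carbon as methyl formate to leave the γ-hydroxybutenolide; the hemiacetal carbon is racemic and is settled in step 2.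

Step 2
Reactants: 3 5-hydroxyfuran-2(5H)-one; 4 (−)-menthol
Product: 6 (5R)-5-(l-menthyloxy)furan-2(5H)-one, via (5S)-epimeric menthyl acetal 5 (not isolated)
Conditions: p-TsOH·H2O (cat.), toluene, reflux, Dean–Stark; crystallisation from petroleum ether, −20 °C; mother liquor re-equilibrated (p-TsOH cat.) and recrystallised
Reagents that add atoms: none
Why: Acid-catalysed acetalisation of the cyclic hemiacetal (pseudo-ester formation) gives both C5 epimers, which interconvert through the ring oxocarbenium ion, so crystallisation of the less soluble (5R) epimer should funnel the material into one diastereomer (crystallisation-induced diastereomer transformation) and set C5.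

Step 3
Reactants: 6 (5R)-5-(l-menthyloxy)furan-2(5H)-one
Product: 8 (5R)-3-bromo-5-(l-menthyloxy)furan-2(5H)-one, via trans-3,4-dibromolactone 7 (not isolated)
Conditions: Br2 (1.05 equiv), CH2Cl2, 0 °C; then Et3N (1.2 equiv), 0 → 20 °C
Reagents that add atoms: bromine, BrBr
Why: Bromination–dehydrobromination: anti addition of Br2 to the enoate (7 is drawn as the isomer with the C4 bromine anti to the menthyloxy group; the other trans-dibromide converges), then E1cB loss of the β-bromide after deprotonation at C3, returns the conjugated butenolide with bromine at C3 and leaves the C5 acetal untouched.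

Step 4
Reactants: 8 (5R)-3-bromo-5-(l-menthyloxy)furan-2(5H)-one; 9 3,4,5-trimethoxybenzyl chloride
Product: 11 (5R)-5-(l-menthyloxy)-3-(3,4,5-trimethoxybenzyl)furan-2(5H)-one, via (3,4,5-trimethoxybenzyl)zinc chloride 10 (not isolated)
Conditions: 9, Zn dust (1.5 equiv), LiCl (1.5 equiv), THF, 25 °C; then 8, Pd(OAc)2 (2 mol%), SPhos (4 mol%), THF, 25 °C
Reagents that add atoms: none
Why: Negishi coupling: LiCl-promoted zinc insertion into the benzylic chloride gives a benzylzinc without β-hydrogens, which couples under palladium catalysis with the electron-poor α-bromoenoate (easy oxidative addition), and the neutral, non-basic conditions should leave the C5 acetal stereocentre intact.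

Step 5
Reactants: 11 (5R)-5-(l-menthyloxy)-3-(3,4,5-trimethoxybenzyl)furan-2(5H)-one; 12 3,4,5-trimethoxyphenylacetic acid
Product: 14 (3R,4R,5R)-5-(l-menthyloxy)-3,4-bis(3,4,5-trimethoxybenzyl)dihydrofuran-2(3H)-one, via cis-(3S) adduct 13 (not isolated)
Conditions: 12 (2 equiv), 4CzIPN (2,4,5,6-tetra(carbazol-9-yl)isophthalonitrile, 2 mol%), K2HPO4 (1.2 equiv), degassed DMF, blue LEDs (450 nm), 25 °C; then DBU (3 equiv), 40 °C
Reagents that add atoms: none
Why: Excited 4CzIPN oxidises the carboxylate of 12, CO2 is lost, and the nucleophilic 3,4,5-trimethoxybenzyl radical adds to the unsubstituted, electron-poor C4 of 11; the tertiary α-acyl radical at C3 is then reduced by the photocatalyst radical anion to the lactone enolate and protonated, closing a redox-neutral cycle. The closest known reaction type is the photoredox decarboxylative Giese addition of arylacetic acids to α,β-unsaturated esters and lactones, together with the anti-selective radical additions to 5-alkoxyfuran-2(5H)-ones. No ring is closed; the lactone ring is carried through intact. C4 is set (R) by the adjacent C5 menthyloxy group, which shields one face so that the radical enters anti to it. C3 is first set by protonation, expected mainly anti to the new C4 benzyl group (cis adduct 13), and DBU then equilibrates it through the enolate to the all-trans (3R) arrangement under thermodynamic control. The step needs regioselectivity for C4 over C3, secured by the C3 benzyl group and the polarity of the enoate, and oxidation of the carboxylate in preference to the trimethoxyarenes without epimerisation of the γ-acidic C5, secured by the low oxidation potential of the arylacetate and the mild phosphate base.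

Step 6
Reactants: 14 (3R,4R,5R)-5-(l-menthyloxy)-3,4-bis(3,4,5-trimethoxybenzyl)dihydrofuran-2(3H)-one
Product: 17 (−)-cubebininolide [(3R,4R)-3,4-bis(3,4,5-trimethoxybenzyl)dihydrofuran-2(3H)-one], via potassium formyl carboxylate 15 (not isolated), via potassium hydroxy carboxylate 16 (not isolated)
Conditions: NaBH4 (3 equiv), KOH (3 equiv), EtOH/H2O, 0 → 25 °C; then 2 M HCl to pH 1, 25 °C
Reagents that add atoms: potassium hydroxide, [K+].[OH-] (after opening and re-closure of the lactone, the hydroxide oxygen can remain as the carbonyl oxygen)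
Why: Saponification of the pseudo-ester releases the hemiacetal, which collapses to the aldehyde with loss of menthol; NaBH4 reduces the aldehyde as it forms and acid lactonisation closes the ring onto the untouched carboxyl, so C4 (α to the transient aldehyde) and C3 (α to a carboxylate, not enolised) should keep their configuration.

**Compound list**
1 | furfural | O=Cc1ccco1 | starting material
2 | 2,3,7-trioxabicyclo[2.2.1]hept-5-ene-1-carbaldehyde (furan endoperoxide, racemic) | O=CC12OOC(C=C1)O2 | intermediate
3 | 5-hydroxyfuran-2(5H)-one (racemic) | OC1OC(=O)C=C1 | intermediate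
4 | (−)-menthol, (1R,2S,5R)-2-isopropyl-5-methylcyclohexan-1-ol | CC(C)[C@@H]1CC[C@@H](C)C[C@H]1O | starting material
5 | (5S)-5-(l-menthyloxy)furan-2(5H)-one | CC(C)[C@@H]1CC[C@@H](C)C[C@H]1O[C@H]2OC(=O)C=C2 | intermediate
6 | (5R)-5-(l-menthyloxy)furan-2(5H)-one | CC(C)[C@@H]1CC[C@@H](C)C[C@H]1O[C@@H]2OC(=O)C=C2 | intermediate
7 | (3S,4S,5R)-3,4-dibromo-5-(l-menthyloxy)dihydrofuran-2(3H)-one | CC(C)[C@@H]1CC[C@@H](C)C[C@H]1O[C@@H]2OC(=O)[C@H](Br)[C@H]2Br | intermediate
8 | (5R)-3-bromo-5-(l-menthyloxy)furan-2(5H)-one | CC(C)[C@@H]1CC[C@@H](C)C[C@H]1O[C@@H]2OC(=O)C(Br)=C2 | intermediate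
9 | 3,4,5-trimethoxybenzyl chloride | COc1cc(CCl)cc(OC)c1OC | starting material
10 | (3,4,5-trimethoxybenzyl)zinc chloride (LiCl-solvated, in THF) | COc1cc(C[Zn]Cl)cc(OC)c1OC | intermediate
11 | (5R)-5-(l-menthyloxy)-3-(3,4,5-trimethoxybenzyl)furan-2(5H)-one | CC(C)[C@@H]1CC[C@@H](C)C[C@H]1O[C@@H]2OC(=O)C(Cc3cc(OC)c(OC)c(OC)c3)=C2 | intermediate
12 | 3,4,5-trimethoxyphenylacetic acid | COc1cc(CC(=O)O)cc(OC)c1OC | starting material
13 | (3S,4R,5R)-5-(l-menthyloxy)-3,4-bis(3,4,5-trimethoxybenzyl)dihydrofuran-2(3H)-one (3,4-cis) | CC(C)[C@@H]1CC[C@@H](C)C[C@H]1O[C@@H]2OC(=O)[C@@H](Cc3cc(OC)c(OC)c(OC)c3)[C@H]2Cc4cc(OC)c(OC)c(OC)c4 | intermediate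
14 | (3R,4R,5R)-5-(l-menthyloxy)-3,4-bis(3,4,5-trimethoxybenzyl)dihydrofuran-2(3H)-one (all-trans) | CC(C)[C@@H]1CC[C@@H](C)C[C@H]1O[C@@H]2OC(=O)[C@H](Cc3cc(OC)c(OC)c(OC)c3)[C@H]2Cc4cc(OC)c(OC)c(OC)c4 | intermediate
15 | potassium (2R,3R)-4-oxo-2,3-bis(3,4,5-trimethoxybenzyl)butanoate | [K+].[O-]C(=O)[C@H](Cc1cc(OC)c(OC)c(OC)c1)[C@H](C=O)Cc1cc(OC)c(OC)c(OC)c1 | intermediate
16 | potassium (2R,3R)-4-hydroxy-2,3-bis(3,4,5-trimethoxybenzyl)butanoate | [K+].[O-]C(=O)[C@H](Cc1cc(OC)c(OC)c(OC)c1)[C@H](CO)Cc1cc(OC)c(OC)c(OC)c1 | intermediate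
17 | (−)-cubebininolide, (3R,4R)-3,4-bis(3,4,5-trimethoxybenzyl)dihydrofuran-2(3H)-one | COc1cc(C[C@H]2COC(=O)[C@@H]2Cc2cc(OC)c(OC)c(OC)c2)cc(OC)c1OC | target

**Step count and risks**
Total step count: 6. Longest linear sequence: 6 steps (1 → 17); chloride 9 and acid 12 are bought and enter directly.

Steps most likely to fail:

1. Step 5 (key step). The stabilised benzylic radical may add too slowly to the trisubstituted butenolide, so that radical dimerisation and simple reduction win; the base could also erode the C5 acetal centre before addition. The fallback uses anionic chemistry, sets out from compound 6 and comes back at compound 14. 2-(3,4,5-Trimethoxyphenyl)-1,3-dithiane F1 (from 3,4,5-trimethoxybenzaldehyde and propane-1,3-dithiol, BF3·OEt2, CH2Cl2) is deprotonated with n-BuLi (THF, −78 °C) to the 2-lithiodithiane F2. F2 adds to C4 of 6 anti to the menthyloxy group to give the lithium enolate F3. F3 is trapped in the same flask with 3,4,5-trimethoxybenzyl bromide anti to the new C4 substituent to give the dithianyl lactone F4. Raney Ni (EtOH, reflux) removes the dithiane and returns the route to 14.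

2. Step 4. Protodebromination of 8, uncatalysed conjugate addition of the organozinc, or decomposition of the α-bromobutenolide may outrun the cross-coupling. The fallback changes the order of bond formation, sets out from compound 6 and comes back at compound 14. Compound 6 is taken directly into the decarboxylative radical addition with acid 12 (conditions of step 5 without DBU) to give the β-benzyl lactone (4R,5R)-5-(l-menthyloxy)-4-(3,4,5-trimethoxybenzyl)dihydrofuran-2(3H)-one F5. LDA (THF, −78 °C) converts it into the lithium enolate F6, which is alkylated with 3,4,5-trimethoxybenzyl bromide anti to the C4 substituent to give 14.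

3. Step 6. The transient aldehyde may enolise under KOH before reduction, which would epimerise C4, or relactonisation may be incomplete. The fallback sets out from compound 14 and comes back at compound 17. LiAlH4 (THF, 0 → 25 °C) reduces both the lactone and the masked aldehyde, with loss of menthol, to (2R,3R)-2,3-bis(3,4,5-trimethoxybenzyl)butane-1,4-diol F7. Oxidative lactonisation with TEMPO (cat.) and PhI(OAc)2 (CH2Cl2, 25 °C) proceeds through the lactol (3R,4R)-3,4-bis(3,4,5-trimethoxybenzyl)tetrahydrofuran-2-ol F8 to 17. Because the two aryl groups are identical, F7 is C2-symmetric and oxidation at either hydroxymethyl group gives the same lactone.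

**Further compounds**
F1 | step 5 | 2-(3,4,5-trimethoxyphenyl)-1,3-dithiane | COc1cc(C2SCCCS2)cc(OC)c1OC
F2 | step 5 | 2-lithio-2-(3,4,5-trimethoxyphenyl)-1,3-dithiane | [Li]C1(SCCCS1)c1cc(OC)c(OC)c(OC)c1
F3 | step 5 | lithium enolate of (4R,5R)-5-(l-menthyloxy)-4-[2-(3,4,5-trimethoxyphenyl)-1,3-dithian-2-yl]dihydrofuran-2(3H)-one | CC(C)[C@@H]1CC[C@@H](C)C[C@H]1O[C@@H]2OC(O[Li])=C[C@H]2C3(SCCCS3)c4cc(OC)c(OC)c(OC)c4
F4 | step 5 | (3R,4R,5R)-5-(l-menthyloxy)-3-(3,4,5-trimethoxybenzyl)-4-[2-(3,4,5-trimethoxyphenyl)-1,3-dithian-2-yl]dihydrofuran-2(3H)-one | CC(C)[C@@H]1CC[C@@H](C)C[C@H]1O[C@@H]2OC(=O)[C@H](Cc3cc(OC)c(OC)c(OC)c3)[C@H]2C4(SCCCS4)c5cc(OC)c(OC)c(OC)c5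
F5 | step 4 | (4R,5R)-5-(l-menthyloxy)-4-(3,4,5-trimethoxybenzyl)dihydrofuran-2(3H)-one | CC(C)[C@@H]1CC[C@@H](C)C[C@H]1O[C@@H]2OC(=O)C[C@H]2Cc3cc(OC)c(OC)c(OC)c3
F6 | step 4 | lithium enolate of (4R,5R)-5-(l-menthyloxy)-4-(3,4,5-trimethoxybenzyl)dihydrofuran-2(3H)-one | CC(C)[C@@H]1CC[C@@H](C)C[C@H]1O[C@@H]2OC(O[Li])=C[C@H]2Cc3cc(OC)c(OC)c(OC)c3
F7 | step 6 | (2R,3R)-2,3-bis(3,4,5-trimethoxybenzyl)butane-1,4-diol | OC[C@H](Cc1cc(OC)c(OC)c(OC)c1)[C@H](CO)Cc1cc(OC)c(OC)c(OC)c1
F8 | step 6 | (3R,4R)-3,4-bis(3,4,5-trimethoxybenzyl)tetrahydrofuran-2-ol (anomeric mixture) | C1OC(O)[C@H](Cc2cc(OC)c(OC)c(OC)c2)[C@H]1Cc1cc(OC)c(OC)c(OC)c1
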